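**Retrosynthetic overview**
1. Ring A is made last and is the only ring constructed: C5–C8 and their four oxygens come from squaric acid (1) via dimethyl squarate (2).
2. Ring B comes from catechol (3) via veratrole (4), aryl tert-butyl ether (5) and boronic acid (6); ring C is bought intact as 4H-pyran-4-one (7).
3. Key disconnection, C2–C1′: radical (borono-Minisci type) C–H arylation of 7 by the aryl radical from 6 gives 2-arylpyranone 8.
4. C8–C8a and C4a–C5: C6-lithiated 8 adds to 2 with the alkoxide trapped as OMe (9); thermal 4π-opening/6π-closure gives flavone 10, and tBu removal gives Gardenin C (11).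
5. Ring order: B and C (both purchased) are joined first, then A is annulated onto C.

Assumption: the target has no stereocentres or stereoaxes, so "single enantiomer" needs no stereocontrol; the only chiral intermediate (9) is racemic and its stereocentre is destroyed in step 7.

**Step 1**
Reactants: 1 squaric acid
Product: 2 dimethyl squarate (3,4-dimethoxycyclobut-3-ene-1,2-dione)
Conditions: HC(OMe)3, MeOH, reflux, 24 h
Reagents that add atoms: trimethyl orthoformate COC(OC)OC; methanol CO
Why: Vinylogous Fischer esterification driven by orthoformate removal of water, the standard preparation of dimethyl squarate.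

**Step 2**
Reactants: 3 catechol
Product: 4 veratrole (1,2-dimethoxybenzene)
Conditions: MeI (2.5 equiv), K2CO3, acetone, reflux
Reagents that add atoms: iodomethane CI
Why: Double Williamson O-methylation of a simple catechol.

**Step 3**
Reactants: 4 veratrole
Product: 5 1-tert-butoxy-2,3-dimethoxybenzene
Conditions: n-BuLi, TMEDA, Et2O, 0 °C to rt; MgBr2·OEt2, 0 °C; PhCO3t-Bu, 0 °C to rt
Reagents that add atoms: tert-butyl perbenzoate CC(C)(C)OOC(=O)c1ccccc1
Why: OMe-directed ortho-metalation at C3, then transfer of electrophilic t-BuO from the perester to the aryl Grignard (Lawesson–Yang tert-butoxylation) installs the third oxygen already protected as a base-stable, acid-labile aryl tert-butyl ether.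

**Step 4**
Reactants: 5 1-tert-butoxy-2,3-dimethoxybenzene
Product: 6 (3-tert-butoxy-4,5-dimethoxyphenyl)boronic acid
Conditions: [Ir(OMe)(cod)]2 (1.5 mol%), dtbpy (3 mol%), B2pin2, THF, 80 °C; then NaIO4, NH4OAc, acetone/H2O, rt (one pot)
Reagents that add atoms: bis(pinacolato)diboron CC1(C)OB(OC1(C)C)B1OC(C)(C)C(C)(C)O1 (boron); water O (B–OH)
Why: Sterically controlled Ir-catalysed C–H borylation goes to C5, the only C–H with no ortho substituent in a 1,2,3-trisubstituted arene, and periodate cleaves the pinacol ester to the boronic acid.

**Step 5 (key step)**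
Reactants: 6 (3-tert-butoxy-4,5-dimethoxyphenyl)boronic acid; 7 4H-pyran-4-one (5 equiv, excess recovered)
Product: 8 2-(3-tert-butoxy-4,5-dimethoxyphenyl)-4H-pyran-4-one
Conditions: AgNO3 (0.2 equiv), K2S2O8 (3 equiv), TFA (1 equiv), CH2Cl2/H2O 1:1, rt
Reagents that add atoms: none
Why: Proposed new method: Ag(I)/persulfate oxidises the boronic acid to the aryl radical, which adds to C2 of the pyranone (the enone β-carbon, and the α-position of the 4-hydroxypyrylium formed with TFA), and the delocalised adduct radical loses H+/e− to persulfate to restore the pyranone, forming the C2–C1′ bond; excess 7 suppresses 2,6-diarylation and the tBu ether tolerates dilute aqueous TFA (cf. Tyr(tBu)); the closest known reactions are the borono-Minisci C–H arylation of protonated heteroarenes and quinones with arylboronic acids, and radical C2-functionalisation of chromones.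

**Step 6**
Reactants: 8 2-(3-tert-butoxy-4,5-dimethoxyphenyl)-4H-pyran-4-one; 2 dimethyl squarate
Product: 9 rac-4-[6-(3-tert-butoxy-4,5-dimethoxyphenyl)-4-oxo-4H-pyran-2-yl]-2,3,4-trimethoxycyclobut-2-en-1-one
Conditions: LiTMP (1.1 equiv), THF, −78 °C, 20 min; cannulate into 2 (1.2 equiv), THF, −78 °C; MeOTf (1.3 equiv), −78 to −20 °C
Reagents that add atoms: methyl triflate COS(=O)(=O)C(F)(F)F
Why: Kinetic deprotonation by the hindered amide at the unhindered C6–H (vinylic, α to ring oxygen, by analogy with C2-metalation of chromones and 4-pyranones by TMP bases) gives an α-alkoxyvinyllithium that adds 1,2 to a squarate carbonyl (Moore/Liebeskind addition), and the far more nucleophilic lithium alkoxide is methylated in situ to become the future 8-OMe; the new quaternary centre is racemic and is erased in step 7.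

**Step 7**
Reactants: 9 (racemic cyclobutenone)
Product: 10 2-(3-tert-butoxy-4,5-dimethoxyphenyl)-5-hydroxy-6,7,8-trimethoxy-4H-chromen-4-one
Conditions: p-xylene (0.02 M), 138 °C, 1–2 h, Ar; concentrate
Reagents that add atoms: none
Why: Moore–Liebeskind ring expansion: 4π-electrocyclic opening (OMe rotates outward) gives a dienylketene, 6π-closure of the ketene carbon onto pyranone C5 and tautomerisation give the fully substituted A ring, with 5-OH from the ketene carbonyl and 8-OMe from the trapped alkoxide; the aryl tert-butyl ether is stable under neutral thermolysis.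

**Step 8**
Reactants: 10 2-(3-tert-butoxy-4,5-dimethoxyphenyl)-5-hydroxy-6,7,8-trimethoxy-4H-chromen-4-one
Product: 11 Gardenin C (5-hydroxy-2-(3-hydroxy-4,5-dimethoxyphenyl)-6,7,8-trimethoxy-4H-chromen-4-one)
Conditions: TFA/CH2Cl2 (1:3), anisole (5 equiv), 0 °C to rt, 1 h
Reagents that add atoms: none
Why: Acid-mediated SN1/E1 cleavage of the aryl tert-butyl ether (tert-butyl ether deprotection) releases the 3′-OH, with anisole trapping the tert-butyl cation; the methyl ethers and the flavone core are inert to TFA at room temperature.

Steps 7 and 8 can be telescoped (solvent swap, no purification of 10), but are counted separately.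

**Compound list**
1 | squaric acid | O=C1C(O)=C(O)C1=O | starting material
2 | dimethyl squarate | COC1=C(OC)C(=O)C1=O | intermediate
3 | catechol | Oc1ccccc1O | starting material
4 | veratrole | COc1ccccc1OC | intermediate
5 | 1-tert-butoxy-2,3-dimethoxybenzene | COc1cccc(OC(C)(C)C)c1OC | intermediate
6 | (3-tert-butoxy-4,5-dimethoxyphenyl)boronic acid | COc1cc(B(O)O)cc(OC(C)(C)C)c1OC | intermediate
7 | 4H-pyran-4-one | O=c1ccocc1 | starting material
8 | 2-(3-tert-butoxy-4,5-dimethoxyphenyl)-4H-pyran-4-one | COc1cc(-c2cc(=O)cco2)cc(OC(C)(C)C)c1OC | intermediate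
9 | rac-4-[6-(3-tert-butoxy-4,5-dimethoxyphenyl)-4-oxo-4H-pyran-2-yl]-2,3,4-trimethoxycyclobut-2-en-1-one | COC1=C(OC)C(OC)(c2cc(=O)cc(-c3cc(OC)c(OC)c(OC(C)(C)C)c3)o2)C1=O | intermediate (racemic)
10 | 2-(3-tert-butoxy-4,5-dimethoxyphenyl)-5-hydroxy-6,7,8-trimethoxy-4H-chromen-4-one | COc1cc(-c2cc(=O)c3c(O)c(OC)c(OC)c(OC)c3o2)cc(OC(C)(C)C)c1OC | intermediate
11 | Gardenin C | COc1cc(-c2cc(=O)c3c(O)c(OC)c(OC)c(OC)c3o2)cc(O)c1OC | target

**Totals**
Total steps: 8.
Longest linear sequence: 7 steps (3 → 4 → 5 → 6 → 8 → 9 → 10 → 11); step 1 is a one-step side branch.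

**Steps most likely to fail, with fallbacks**
1. Step 5 (radical arylation of the pyranone). Risks are C2 versus C3 selectivity, oxidative loss of the electron-rich boronic acid, and low radical-trapping efficiency. Fallback: reverse the order. Lithiate 7 itself, add to 2 with MeOTf trapping and ring-expand to 5-hydroxy-6,7,8-trimethoxychromone. Then run the aryl-radical C–H arylation on the chromone, which has a single C2–H and can take the boronic acid in excess, and finish with the TFA deprotection.
2. Step 6 (C6 versus C3/C5 lithiation, stability of the lithiopyranone, and alkoxide versus pyranone-carbonyl methylation). Fallback: omit MeOTf and isolate the 4-hydroxycyclobutenone. Thermolysis then gives the 5,8-dihydroxy-6,7-dimethoxyflavone from either the C5- or C6-lithiated adduct, and the non-chelated 8-OH is methylated selectively (TMSCHN2, or MeI/K2CO3) before deprotection. This costs one extra step.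
3. Step 3 (perester tert-butoxylation of the aryl-metal may give a modest yield). Fallback: quench the lithiated veratrole with B(OMe)3 then H2O2 to give 2,3-dimethoxyphenol, protect it as the TIPS ether, and replace the final TFA step with TBAF. This also costs one extra step.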